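Target is what this flask is for, but target can turn into over-reaction product after it has formed, so the examiner asks what still stands at the stopping time, and not what has been made.

| flask | substrate | enzyme | remark | time |
|---|---|---|---|---|
| winter | 0.15 M (fed, over 0.60 h) | 0.04 mol% | run made earlier |  |
| Wednesday's | 0.15 M (fed, over 0.60 h) | 0.02 mol% |  | 2.0 h |
| Thursday's | 0.15 M (fed, over 2.0 h) | 0.02 mol% |  | 2.0 h |
| Monday's | 0.15 M (fed, over 6.0 h) | 0.02 mol% |  | 2.0 h |

winter run (percent of the substrate charged)

| time / min | target / % |
|---|---|
| 1.00 | 0.2 |
| 1.33 | 0.7 |
| 2.00 | 5.6 |
| 3.00 | 6.3 |
| 5.00 | 12.4 |
| 8.00 | 19.9 |
| 12.0 | 30.5 |

(scatter of a reading: 1 percentage point)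

- the numbers in the tables scatter by 1 percentage point (one standard deviation)
- steps under discussion: substrate + enzyme -> target + enzyme; target -> over-reaction product
- percentages count the whole charge, also what has not yet gone in
- "hardly changes" means that all values lie within two and a half points (for a concentration: within two and a half percent of the largest)
- no earlier run changes the charge of enzyme; that part of a forecast is a guess
- a step back or a flat step of under half a point counts as no turn

- amount of target at the end, in percent of the substrate charged for Wednesday's, Thursday's, Monday's, in this order
- the shape of the row from first to last (hardly changes / rises, then falls / falls all the way / falls, then rises / rises all the way)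

"What does the winter run show?" Target climbs just behind the feed and reads 30.5% at 12.0 min.

"Is that shortfall a lag or a loss?" A constant lag shifts the curve and leaves its slope equal to the feed, while a first-order loss bends the slope below the feed. So I compare gains, and I work with the fraction left. Between 5.00 min and 12.0 min the feed put in 19.4% and target gained 18 percentage points, so the fraction left reads 93.1%.

"Where is that weak?" The gap is 1.4 points, close to the scatter of 1 point, so this is a rough reading and a zero loss is not excluded. I commit to it anyway.

"What time constant follows?" On a steady feed, the gain divided by the feed is the fraction left of what went in first. That material is 8.50 min old at the middle of the interval, which gives 1.98 h, the lifetime of target, the time constant of its loss.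

"And the three flasks?" My rule is that target at the end equals the share fed times the fraction left at the mean age of what went in. This gives 42.3% for Wednesday's, 60.3% for Thursday's and 20.1% for Monday's. Thursday's stands above both others, so my row rises, then falls.

The forecast gives 99%, 98% and 33%, with the shape falls all the way, on the ground “I assume none is seen”. My reckoning differs from it in the numbers and in the shape.

The flask gives 32.3%, 54.6% and 18.2%, and the row rises, then falls.

    substrate + enzyme → target + enzyme, rate k1*[substrate]*[enzyme]/(1 + ([substrate]/Km1)) (0.331 M, k = 521 M⁻¹ s⁻¹)
    target → over-reaction product (k = 1.88 × 10⁻⁴ s⁻¹)

Wednesday's flask shows the reason: without the conversion of target into over-reaction product it ends at 100% and with it at 32.3%. With substrate at 0% at 1.00 h, target falls from 63.5% to 32.3% by 2.00 h, where the lifetime carried across that hour gives 38.3%. Monday's flask, with a third fed, is reckoned by the same rule at 20.1%. Monday's flask holds 18.2%, and the conversion of target into over-reaction product is part of the reason for that figure: with that step taken away, Monday's flask holds 33.0%.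

(The numbers in the tables are simulated for substances that don't exist; noise was put on by code.)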